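**Retrosynthetic overview**

1. Stereochemical sources: ring C1 is bought in (R)-carvone 1 and relayed to C6, C5 and C3/C4; side-chain C10 is bought in methyl (S)-glycerate acetonide 2 and relayed to C8.
2. Last bond: the C10–C11 oxirane, by SN2 closure of a C10 mesylate (inversion) after angeloylation of C8–OH; C8–OH comes from a 1,3-anti hydroxyl-directed reduction of a β-hydroxy enone.
3. Key disconnection C8–C9: nickel-electrocatalysed acylative opening of a terminal epoxide (C9–C11 unit) by a ring-bearing α-methylene carboxylic acid (C8); this is the proposed new step.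
4. The acid comes from allylic oxidation of the isopropenyl group of a carvone-derived epoxy diangelate (Rubottom oxidation, Luche reduction, hydroxyl-directed epoxidation, double angeloylation).
5. Ring order: cyclohexane bought; ring oxirane (step 3); transient terminal oxirane of the C5 unit (step 8, opened in step 9); side-chain oxirane (step 12).

Assumption and labels: 1, 2 (sold as the (S)-serine-derived acetonide ester) and angelic acid are bought; atoms are labelled as in the target: ring C1 (bears the side chain), C2 (CH2), C3/C4 (oxirane, CH3 on C4), C5 and C6 (acyloxy, C6 next to C1), chain C7 (=C14H2), C8 (acyloxy), C9 (CH2), C10/C11 (oxirane, two CH3 on C11); the target is (1S,3S,4S,5R,6S,8S,10R) in these labels.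

**Route**

Step 1
Reactants: 1 (R)-carvone
Product: 5 (5S,6S)-6-hydroxy-2-methyl-5-(prop-1-en-2-yl)cyclohex-2-en-1-one (trans-6-hydroxycarvone), via silyl dienol ether 3 (not isolated), via 6-silyloxy ketone 4 (not isolated)
Conditions: LiN(iPr)2, THF, −78 °C, then TMSCl; mCPBA, hexane, −20 °C; citric acid (cat.), MeOH, 0 °C
Reagents that add atoms: mCPBA, OOC(=O)c1cccc(Cl)c1
Why: LiN(iPr)2 removes the kinetic α′ proton at C6 to give the cross-conjugated silyl dienol ether, and the Rubottom oxidation (peracid epoxidation of the enol ether, silyl shift, desilylation) delivers oxygen to the face anti to the isopropenyl-bearing C1, so the new C6 centre is trans to C1.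

Step 2
Reactants: 5 trans-6-hydroxycarvone
Product: 6 (1S,2S,6S)-3-methyl-6-(prop-1-en-2-yl)cyclohex-3-ene-1,2-diol
Conditions: NaBH4, CeCl3·7H2O, MeOH, −78 °C
Reagents that add atoms: none
Why: Luche reduction gives clean carbonyl reduction with axial hydride attack on the half-chair whose C1 and C6 substituents are equatorial, so the new C5 hydroxyl is equatorial, trans to C6–OH and cis to the C1 substituent (as in cis-carveol from carvone).

Step 3
Reactants: 6 the cyclohexene diol
Product: 7 (1R,2R,3S,4S,6S)-1-methyl-4-(prop-1-en-2-yl)-7-oxabicyclo[4.1.0]heptane-2,3-diol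
Conditions: VO(acac)2 (3 mol%), t-BuOOH (1.1 equiv), CH2Cl2, 0 °C to rt
Reagents that add atoms: tert-butyl hydroperoxide, CC(C)(C)OO
Why: Hydroxyl-directed epoxidation, in which the vanadium alkoxide of the allylic C5–OH delivers the peroxide oxygen to its own face of C3=C4, sets C3 and C4 with the oxirane cis to C5–O, while the isopropenyl alkene, only homoallylic to C6–OH, reacts far more slowly.

Step 4
Reactants: 7 the epoxy diol
Product: 9 (1S,2R,3S,4S,6S)-1-methyl-4-(prop-1-en-2-yl)-7-oxabicyclo[4.1.0]heptane-2,3-diyl bis[(2Z)-2-methylbut-2-enoate], via C6 mono-angelate 8 (not isolated)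
Conditions: angelic acid, 2,4,6-Cl3C6H2COCl, Et3N, toluene, rt; then 7, 75 °C
Reagents that add atoms: angelic acid, C/C=C(/C)C(=O)O
Why: Yamaguchi-type esterification through the angelic 2,4,6-trichlorobenzoic mixed anhydride without a nucleophilic catalyst acylates both secondary hydroxyls with retention at C5 and C6 and without Z to E isomerisation to tiglate.

Step 5
Reactants: 9 the epoxy diangelate
Product: 10 (1S,2R,3S,4S,6S)-4-(3-hydroxyprop-1-en-2-yl)-1-methyl-7-oxabicyclo[4.1.0]heptane-2,3-diyl bis[(2Z)-2-methylbut-2-enoate]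
Conditions: SeO2 (0.5 equiv), t-BuOOH (3 equiv), salicylic acid (10 mol%), CH2Cl2, rt
Reagents that add atoms: tert-butyl hydroperoxide, CC(C)(C)OO
Why: SeO2 allylic oxidation (ene reaction then 2,3-sigmatropic shift) hydroxylates the isopropenyl methyl and returns the double bond to C7=C14, as established for isopropenyl groups of eudesmanes, while the electron-poor angelate alkenes are inert and no stereocentre is touched.

Step 6
Reactants: 10 the allylic alcohol
Product: 12 (1S,2R,3S,4S,6S)-4-(1-carboxyethenyl)-1-methyl-7-oxabicyclo[4.1.0]heptane-2,3-diyl bis[(2Z)-2-methylbut-2-enoate], via enal 11 (not isolated)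
Conditions: TEMPO (10 mol%), PhI(OAc)2, CH2Cl2, rt; then NaClO2, NaH2PO4, 2-methyl-2-butene, t-BuOH/H2O, 0 °C
Reagents that add atoms: sodium chlorite, [Na+].[O-]Cl=O
Why: Oxoammonium (TEMPO) oxidation stops at the enal and Pinnick oxidation then gives the α-methylene acid under buffered conditions that spare the oxirane, the angelates and the C1 centre.

Step 7
Reactants: 2 methyl (S)-2,2-dimethyl-1,3-dioxolane-4-carboxylate
Product: 14 (S)-3-methylbutane-1,2,3-triol, via tertiary alcohol acetonide 13 (not isolated)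
Conditions: MeMgBr (3 equiv), THF, 0 °C; then 1 M aq HCl, rt
Reagents that add atoms: methylmagnesium bromide, C[Mg]Br
Why: Double Grignard addition to the ester builds C11 with its two methyl groups without touching the adjacent C10 centre, and aqueous acid then hydrolyses the terminal acetonide.

Step 8
Reactants: 14 (S)-3-methylbutane-1,2,3-triol
Product: 16 (S)-2-(oxiran-2-yl)propan-2-ol, via primary tosylate 15 (not isolated)
Conditions: TsCl (1.05 equiv), Bu2SnO (2 mol%), Et3N, CH2Cl2, 0 °C; then K2CO3, MeOH, 0 °C, 20 min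
Reagents that add atoms: none
Why: Tin-acetal-catalysed sulfonylation is selective for the primary hydroxyl, and intramolecular Williamson etherification by the C10 oxygen closes the terminal oxirane with the C10–O bond intact (retention), the short cold base treatment avoiding Payne rearrangement.

Step 9
Reactants: 12 the α-methylene acid; 16 (S)-2-(oxiran-2-yl)propan-2-ol
Product: 19 (1S,2R,3S,4S,6S)-4-[(5S)-5,6-dihydroxy-6-methyl-3-oxohept-1-en-2-yl]-1-methyl-7-oxabicyclo[4.1.0]heptane-2,3-diyl bis[(2Z)-2-methylbut-2-enoate], via mixed anhydride 17 (not isolated), via iodohydrin 18 (not isolated)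
Conditions: 12, Boc2O, MgCl2, DMA, rt; then 16 (1.5 equiv), NaI (25 mol%), Et3N·HCl, NiBr2(MeOCH2CH2OMe) (10 mol%), 4,4′-di-tert-butyl-2,2′-bipyridine (12 mol%), Zn anode, graphite cathode, undivided cell, 4 mA, 2.5 F/mol, DMA, 25 °C
Reagents that add atoms: none
Why: Proposed new method: a nickel-electrocatalysed acylative opening of a terminal epoxide (a base-free formal aldol union) in which iodide opens acid-activated 16 at its unhindered CH2 (C9) to iodohydrin 18, cathodically formed zerovalent nickel inserts into the acyl C–O bond of mixed anhydride 17, monovalent nickel abstracts iodine from 18, and the primary β-hydroxyalkyl radical is trapped by the divalent acyl nickel species (about 10^7 to 10^8 M^-1 s^-1, faster than Giese addition to the α-branched acrylate) before reductive elimination forms the C8–C9 bond, while the C10–O bond is never broken so the bought (S) centre is kept; the closest known reaction types are the nickel-catalysed reductive cross-electrophile coupling of epoxides with aryl halides under iodide co-catalysis and the nickel-catalysed reductive ketone synthesis from anhydride-activated carboxylic acids and alkyl iodides, neither shown for an epoxide and acyl pair nor for an α-methylene acyl partner under electrolysis.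

Step 10
Reactants: 19 the β-hydroxy enone
Product: 20 (1S,2R,3S,4S,6S)-1-methyl-4-[(3S,5S)-3,5,6-trihydroxy-6-methylhept-1-en-2-yl]-7-oxabicyclo[4.1.0]heptane-2,3-diyl bis[(2Z)-2-methylbut-2-enoate]
Conditions: Me4NBH(OAc)3, MeCN/AcOH (1:1), −30 °C
Reagents that add atoms: none
Why: Evans–Saksena reduction, in which the triacetoxyborohydride exchanges onto the C10 hydroxyl and delivers hydride intramolecularly through a chair transition state, gives the 1,3-anti diol and thus the (8S) carbinol, with reduction only at the enone carbonyl.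

Step 11
Reactants: 20 the triol
Product: 21 (1S,2R,3S,4S,6S)-4-[(3S,5S)-5,6-dihydroxy-6-methyl-3-{[(2Z)-2-methylbut-2-enoyl]oxy}hept-1-en-2-yl]-1-methyl-7-oxabicyclo[4.1.0]heptane-2,3-diyl bis[(2Z)-2-methylbut-2-enoate]
Conditions: angelic acid (1.3 equiv), 2,4,6-Cl3C6H2COCl, Et3N, toluene, rt; then 20, 50 °C
Reagents that add atoms: angelic acid, C/C=C(/C)C(=O)O
Why: Mixed-anhydride (Yamaguchi-type) esterification acylates the allylic C8 hydroxyl with retention in preference to the neopentyl-like C10 hydroxyl, which is flanked by the quaternary C11 and hydrogen-bonded to its hydroxyl, and to the tertiary C11 hydroxyl.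

Step 12
Reactants: 21 the triangelate diol
Product: 23 (1S,2R,3S,4S,6S)-4-{(3S)-4-[(2R)-3,3-dimethyloxiran-2-yl]-3-{[(2Z)-2-methylbut-2-enoyl]oxy}but-1-en-2-yl}-1-methyl-7-oxabicyclo[4.1.0]heptane-2,3-diyl bis[(2Z)-2-methylbut-2-enoate] (target), via C10 mesylate 22 (not isolated)
Conditions: MsCl, Et3N, CH2Cl2, −20 °C; then K2CO3, MeOH, 0 °C
Reagents that add atoms: none
Why: Sulfene mesylation occurs at the only remaining secondary hydroxyl, and base then triggers an intramolecular Williamson (SN2) closure by the tertiary C11 alkoxide with inversion at C10 (S to R), the standard conversion of such a secondary–tertiary diol into its oxirane, which completes the target.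

**Compound list**

1 | (R)-carvone, (5R)-2-methyl-5-(prop-1-en-2-yl)cyclohex-2-en-1-one | C=C(C)[C@@H]1CC=C(C)C(=O)C1 | starting material
2 | methyl (S)-2,2-dimethyl-1,3-dioxolane-4-carboxylate | COC(=O)[C@@H]1COC(C)(C)O1 | starting material
3 | (R)-trimethyl{[6-methyl-3-(prop-1-en-2-yl)cyclohexa-1,5-dien-1-yl]oxy}silane (kinetic silyl dienol ether of 1) | C=C(C)[C@@H]1CC=C(C)C(O[Si](C)(C)C)=C1 | intermediate
4 | (5S,6S)-2-methyl-5-(prop-1-en-2-yl)-6-[(trimethylsilyl)oxy]cyclohex-2-en-1-one | C=C(C)[C@@H]1CC=C(C)C(=O)[C@H]1O[Si](C)(C)C | intermediate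
5 | (5S,6S)-6-hydroxy-2-methyl-5-(prop-1-en-2-yl)cyclohex-2-en-1-one (6-OH trans to isopropenyl) | C=C(C)[C@@H]1CC=C(C)C(=O)[C@H]1O | intermediate
6 | (1S,2S,6S)-3-methyl-6-(prop-1-en-2-yl)cyclohex-3-ene-1,2-diol (C5-OH cis to isopropenyl, C6-OH trans) | C=C(C)[C@@H]1CC=C(C)[C@H](O)[C@H]1O | intermediate
7 | (1R,2R,3S,4S,6S)-1-methyl-4-(prop-1-en-2-yl)-7-oxabicyclo[4.1.0]heptane-2,3-diol (oxirane cis to C5-OH) | C=C(C)[C@@H]1C[C@@H]2O[C@]2(C)[C@H](O)[C@H]1O | intermediate
8 | (1R,2R,3S,4S,6S)-2-hydroxy-1-methyl-4-(prop-1-en-2-yl)-7-oxabicyclo[4.1.0]heptan-3-yl (2Z)-2-methylbut-2-enoate (C6 mono-angelate) | C=C(C)[C@@H]1C[C@@H]2O[C@]2(C)[C@H](O)[C@H]1OC(=O)/C(C)=C\C | intermediate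
9 | (1S,2R,3S,4S,6S)-1-methyl-4-(prop-1-en-2-yl)-7-oxabicyclo[4.1.0]heptane-2,3-diyl bis[(2Z)-2-methylbut-2-enoate] | C=C(C)[C@@H]1C[C@@H]2O[C@]2(C)[C@H](OC(=O)/C(C)=C\C)[C@H]1OC(=O)/C(C)=C\C | intermediate
10 | (1S,2R,3S,4S,6S)-4-(3-hydroxyprop-1-en-2-yl)-1-methyl-7-oxabicyclo[4.1.0]heptane-2,3-diyl bis[(2Z)-2-methylbut-2-enoate] | OCC(=C)[C@@H]1C[C@@H]2O[C@]2(C)[C@H](OC(=O)/C(C)=C\C)[C@H]1OC(=O)/C(C)=C\C | intermediate
11 | (1S,2R,3S,4S,6S)-1-methyl-4-(3-oxoprop-1-en-2-yl)-7-oxabicyclo[4.1.0]heptane-2,3-diyl bis[(2Z)-2-methylbut-2-enoate] (enal) | O=CC(=C)[C@@H]1C[C@@H]2O[C@]2(C)[C@H](OC(=O)/C(C)=C\C)[C@H]1OC(=O)/C(C)=C\C | intermediate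
12 | (1S,2R,3S,4S,6S)-4-(1-carboxyethenyl)-1-methyl-7-oxabicyclo[4.1.0]heptane-2,3-diyl bis[(2Z)-2-methylbut-2-enoate] (α-methylene acid) | OC(=O)C(=C)[C@@H]1C[C@@H]2O[C@]2(C)[C@H](OC(=O)/C(C)=C\C)[C@H]1OC(=O)/C(C)=C\C | intermediate
13 | (S)-2-(2,2-dimethyl-1,3-dioxolan-4-yl)propan-2-ol | CC(C)(O)[C@@H]1COC(C)(C)O1 | intermediate
14 | (S)-3-methylbutane-1,2,3-triol | CC(C)(O)[C@@H](O)CO | intermediate
15 | (S)-2,3-dihydroxy-3-methylbutyl 4-methylbenzenesulfonate | CC(C)(O)[C@@H](O)COS(=O)(=O)c1ccc(C)cc1 | intermediate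
16 | (S)-2-(oxiran-2-yl)propan-2-ol | CC(C)(O)[C@@H]1CO1 | intermediate
17 | tert-butyl carbonic anhydride of 12 | CC(C)(C)OC(=O)OC(=O)C(=C)[C@@H]1C[C@@H]2O[C@]2(C)[C@H](OC(=O)/C(C)=C\C)[C@H]1OC(=O)/C(C)=C\C | intermediate
18 | (R)-1-iodo-3-methylbutane-2,3-diol | CC(C)(O)[C@@H](O)CI | intermediate
19 | (1S,2R,3S,4S,6S)-4-[(5S)-5,6-dihydroxy-6-methyl-3-oxohept-1-en-2-yl]-1-methyl-7-oxabicyclo[4.1.0]heptane-2,3-diyl bis[(2Z)-2-methylbut-2-enoate] | C=C(C(=O)C[C@H](O)C(C)(C)O)[C@@H]1C[C@@H]2O[C@]2(C)[C@H](OC(=O)/C(C)=C\C)[C@H]1OC(=O)/C(C)=C\C | intermediate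
20 | (1S,2R,3S,4S,6S)-1-methyl-4-[(3S,5S)-3,5,6-trihydroxy-6-methylhept-1-en-2-yl]-7-oxabicyclo[4.1.0]heptane-2,3-diyl bis[(2Z)-2-methylbut-2-enoate] | C=C([C@H](C[C@H](O)C(C)(C)O)O)[C@@H]1C[C@@H]2O[C@]2(C)[C@H](OC(=O)/C(C)=C\C)[C@H]1OC(=O)/C(C)=C\C | intermediate
21 | (1S,2R,3S,4S,6S)-4-[(3S,5S)-5,6-dihydroxy-6-methyl-3-{[(2Z)-2-methylbut-2-enoyl]oxy}hept-1-en-2-yl]-1-methyl-7-oxabicyclo[4.1.0]heptane-2,3-diyl bis[(2Z)-2-methylbut-2-enoate] | C=C([C@H](C[C@H](O)C(C)(C)O)OC(=O)/C(C)=C\C)[C@@H]1C[C@@H]2O[C@]2(C)[C@H](OC(=O)/C(C)=C\C)[C@H]1OC(=O)/C(C)=C\C | intermediate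
22 | (1S,2R,3S,4S,6S)-4-[(3S,5S)-6-hydroxy-5-(methanesulfonyloxy)-6-methyl-3-{[(2Z)-2-methylbut-2-enoyl]oxy}hept-1-en-2-yl]-1-methyl-7-oxabicyclo[4.1.0]heptane-2,3-diyl bis[(2Z)-2-methylbut-2-enoate] | C=C([C@H](C[C@H](OS(C)(=O)=O)C(C)(C)O)OC(=O)/C(C)=C\C)[C@@H]1C[C@@H]2O[C@]2(C)[C@H](OC(=O)/C(C)=C\C)[C@H]1OC(=O)/C(C)=C\C | intermediate
23 | (1S,2R,3S,4S,6S)-4-{(3S)-4-[(2R)-3,3-dimethyloxiran-2-yl]-3-{[(2Z)-2-methylbut-2-enoyl]oxy}but-1-en-2-yl}-1-methyl-7-oxabicyclo[4.1.0]heptane-2,3-diyl bis[(2Z)-2-methylbut-2-enoate] (CNP0258231.3) | C=C([C@H](C[C@H]1OC1(C)C)OC(=O)/C(C)=C\C)[C@@H]1C[C@@H]2O[C@]2(C)[C@H](OC(=O)/C(C)=C\C)[C@H]1OC(=O)/C(C)=C\C | target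

**Step count and risks**

Total steps: 12. Longest linear sequence: 10 (steps 1 to 6, then 9 to 12); steps 7 and 8 make the C5 unit.

Most likely to fail, first: step 5 (SeO2 allylic oxidation). The risks are low conversion, competing attack at the tertiary allylic C1–H and over-oxidation. The fallback sets out from 9: ene-type chlorination of the isopropenyl group with Ca(OCl)2 and CO2 in CH2Cl2/H2O gives the allylic chloride F1, and trimethylamine N-oxide in DMSO converts it into the enal 11, now isolated. The route is rejoined at 11, which the chlorite stage of step 6 takes on to 12.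

Second: step 9 (the proposed new coupling). The risks are Giese addition of the C9 radical to 17 or to the product enone, Payne rearrangement of 16, and acylation of the free hydroxyls. The fallback uses known chemistry and sets out from 12 (and from 14 for the C5 unit). Acid 12 is converted with 2,2′-dipyridyl disulfide and PPh3 into the S-pyridin-2-yl thioester F2. Triol 14 is iodinated at the primary position (I2, PPh3, imidazole) to give 18, here isolated, which is capped with 2-methoxypropene and PPTS as the iodo acetonide F3. The established nickel-catalysed reductive ketone synthesis from a pyridyl thioester and an alkyl iodide (NiCl2(MeOCH2CH2OMe), 4,4′-di-tert-butyl-2,2′-bipyridine, Zn dust, DMA) then gives the ketone acetonide F4. Hydrolysis in 80% aqueous AcOH comes back to the route at 19.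

Third: step 11 (acylation of C8–OH in the presence of C10–OH). The risk is bis-acylation or acylation at C10. The fallback sets out from 20: 2-methoxypropene and PPTS give the 10,11-acetonide F5, the five-membered ring being preferred over a dioxane across the anti-1,3-diol. Angeloylation as in step 11 gives the ester acetonide F6, and 80% aqueous AcOH at 40 °C comes back to the route at 21.

**Further compounds**

F1 | step 5 | (1S,2R,3S,4S,6S)-4-(3-chloroprop-1-en-2-yl)-1-methyl-7-oxabicyclo[4.1.0]heptane-2,3-diyl bis[(2Z)-2-methylbut-2-enoate] | ClCC(=C)[C@@H]1C[C@@H]2O[C@]2(C)[C@H](OC(=O)/C(C)=C\C)[C@H]1OC(=O)/C(C)=C\C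
F2 | step 9 | S-pyridin-2-yl thioester of 12 | O=C(Sc1ccccn1)C(=C)[C@@H]1C[C@@H]2O[C@]2(C)[C@H](OC(=O)/C(C)=C\C)[C@H]1OC(=O)/C(C)=C\C
F3 | step 9 | (R)-4-(iodomethyl)-2,2,5,5-tetramethyl-1,3-dioxolane | CC1(C)OC(C)(C)O[C@H]1CI
F4 | step 9 | 10,11-acetonide of 19 | C=C(C(=O)C[C@@H]1OC(C)(C)OC1(C)C)[C@@H]1C[C@@H]2O[C@]2(C)[C@H](OC(=O)/C(C)=C\C)[C@H]1OC(=O)/C(C)=C\C
F5 | step 11 | 10,11-acetonide of 20 | C=C([C@H](C[C@@H]1OC(C)(C)OC1(C)C)O)[C@@H]1C[C@@H]2O[C@]2(C)[C@H](OC(=O)/C(C)=C\C)[C@H]1OC(=O)/C(C)=C\C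
F6 | step 11 | 10,11-acetonide of 21 | C=C([C@H](C[C@@H]1OC(C)(C)OC1(C)C)OC(=O)/C(C)=C\C)[C@@H]1C[C@@H]2O[C@]2(C)[C@H](OC(=O)/C(C)=C\C)[C@H]1OC(=O)/C(C)=C\C
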